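The easy step came first: from each charge of free catalyst I took away c(impurity), 0.24 mM, assuming that one impurity destroys one catalyst, so that a flask with equal amounts stands at the zero of the scale. In zeta this leaves 0.160 mM, and I called this difference, c(free catalyst) minus c(impurity), the net catalyst. The earlier runs lie on either side of zero: the south run, charged with 0.092 mM of free catalyst, less than its impurity, read no more than 1.3%, while the north run, with a net catalyst of 0.480 mM, read 71.3% at 8.00 h.

in all of them: solid substrate 0.40 M; impurity 0.24 mM
- south: second substrate 0.20 M; free catalyst 0.092 mM; run made earlier
- north: second substrate 0.20 M; free catalyst 0.72 mM; run made earlier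
- zeta: second substrate 0.200 M; free catalyst 0.40 mM; time 8.0 h
- delta: second substrate 0.200 M; free catalyst 0.12 mM; time 8.0 h
- gamma: second substrate 0.200 M; free catalyst 0.80 mM; time 8.0 h
- eta: second substrate 0.200 M; free catalyst 0.60 mM; time 8.0 h
- alpha: second substrate 0.200 M; free catalyst 1.2 mM; time 8.0 h

| run | time / h | target / % |
|---|---|---|
| south | 1.00 | 0.5 |
| south | 3.00 | 0 |
| south | 5.00 | 1.3 |
| south | 8.00 | 0.1 |
| north | 0.667 | 2.7 |
| north | 1.33 | 8.9 |
| north | 3.00 | 23.4 |
| north | 8.00 | 71.3 |

(readings scatter by 0.5 percentage points)

* the flasks put in order of amount of target, in percent of the solid substrate charged, best first, at 8.0 h (zeta / delta / gamma / eta / alpha)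
* the amount of target, in percent of the solid substrate charged of the flask you put first, at 8.0 h
* the amount of target, in percent of the solid substrate charged of the flask you put last, at 8.0 h

- at the start none of the solid substrate is in solution
- what has only dissolved of solid substrate counts as not reacted
- a reading or a percentage of target counts all its forms, free or not

I had to choose the recipe for the next run, so I scaled the north reading by net catalyst. Gamma, at 0.560 mM, came to 83.2%, eta, at 0.360 mM, to 53.5%, and zeta to 23.8%. Delta stood below zero at −0.120 mM, so I expected no target from it. Alpha, at 0.960 mM, scaled to 143%, more than the solid substrate charged, so I ranked alpha first, gave it no number, and chose to charge it.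

The forecast ran alpha > gamma > eta > zeta > delta, with 93% for the first flask and 0.2% for the last, reasoning that “so the impurity seems to kill catalyst”; its order is mine, but it put a number on alpha where I gave none.

The flasks gave alpha > gamma > eta > zeta > delta, with 87.8% in alpha, less than the forecast's number, and 0.0142% in delta.

    crystals ⇌ target, rate k1*(cs1 - [target]) while solid is left; crystals form when [target] > cs1 (solubility = 0.380 M, k = 10.0 /h)
    free catalyst + impurity → spent catalyst (k = 1.90 × 10⁵ /M/h)
    catalyst intermediate B → free catalyst + second product (k = 160 /h)
    catalyst intermediate A → free catalyst + target (k = 500 /h)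
    solid substrate ⇌ starting material, rate k5*(cs5 - [starting material]) while solid is left; crystals form when [starting material] > cs5 (solubility = 0.0880 M, k = 0.590 /h)
    second substrate + free catalyst ⇌ catalyst intermediate B (K = 3.90 /M, k = 1600 /M/h)
    starting material + free catalyst ⇌ catalyst intermediate A (K = 44.0 /M, k = 7000 /M/h)

Delta, at its net catalyst of −0.120 mM, stood with free catalyst at 0% of its charge and impurity at 50.0% of its own. A neighbour flask, delta with c(impurity) cut to 0.0960 mM, has a net catalyst of 0.0240 mM, just above zero, and scaling the north reading gives it 3.56%. That neighbour gave 7.33% of target, twice the scaled figure, with spent catalyst at 80.0% of the catalyst charged.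

(The numbers in the tables stem from a simulated flask on assumed constants; the scatter is artificial.)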